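**Assumptions.** (1) The target has no stereocentres (the C(CH3)2 carbons are not stereogenic), so it is achiral and no enantioselective step is needed. (2) 3-Bromo-5-methoxyphenol is taken as commercially available. (3) The regiochemical outcomes of the directed ortho-lithiations (Steps 2 and 4) and of the iodination (Step 7) are assumed to favour the desired isomers, as explained in each "Why".

## Retrosynthesis
- The last step is a global O-demethylation of the permethyl ether 16.
- The benzofuran is formed in the penultimate step by Pd/Cu Sonogashira coupling and 5-endo-dig cyclisation of the o-iodophenol 15 with the B-ring alkyne 10.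
- The quaternary 1,1-dimethylallyl group on the A ring comes from an aromatic Claisen rearrangement of the O-prenyl ether of 2-iodo-3,5-dimethoxyphenol.
- The B-ring chroman is formed first: ortho-lithiation and prenylation of a bromo-anisole, then acid-mediated 6-endo hydroalkoxylation. A second ortho-lithiation and prenylation, then a Sonogashira coupling, give the alkyne.
- Ring order: chroman (Steps 2–3), then the prenylated B ring (Step 4), then the benzofuran (Step 10).

## Route

**Step 1**
Reactants: 1 (3-bromo-5-methoxyphenol), 2 (chloromethyl methyl ether, MOMCl)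
Product: 3 (1-bromo-3-methoxy-5-(methoxymethoxy)benzene)
Conditions: MOMCl, iPr2NEt, CH2Cl2, 0 °C → rt
Reagents that add atoms: MOMCl, ClCOC
Why: Phenol O-alkylation (MOM protection) differentiates the two oxygens. The MOM ether is a stronger ortho-directing group than OMe, so it controls the site of the next lithiation.

**Step 2**
Reactants: 3, 4 (prenyl bromide)
Product: 5 (1-bromo-5-methoxy-3-(methoxymethoxy)-2-(3-methylbut-2-en-1-yl)benzene)
Conditions: LDA, THF, −78 °C; then CuI (10 mol%), prenyl bromide, −78 °C → rt
Reagents that add atoms: prenyl bromide, BrCC=C(C)C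
Why: Directed ortho-metalation occurs at the C–H flanked by Br and OMOM, which is the most acidic and best coordinated site. Cu-catalysed SN2 alkylation then installs the linear prenyl group. No stereocentre is formed.

**Step 3**
Reactants: 5
Product: 6 (5-bromo-7-methoxy-2,2-dimethylchroman)
Conditions: (i) p-TsOH·H2O, MeOH, 50 °C; (ii) evaporate, TfOH (10 mol%), CH2Cl2, 0 °C → rt (one pot)
Reagents that add atoms: none
Why: MOM cleavage gives the o-prenylphenol. Protonation of the prenyl alkene gives the tertiary cation, which the phenol captures in a Markovnikov 6-endo hydroalkoxylation to form the 2,2-dimethylchroman. Br and OMe are inert, and no stereocentre results.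

**Step 4**
Reactants: 6, 4 (prenyl bromide)
Product: 7 (5-bromo-7-methoxy-2,2-dimethyl-6-(3-methylbut-2-en-1-yl)chroman)
Conditions: LDA, THF, −78 °C; then CuI (10 mol%), prenyl bromide, −78 °C → rt
Reagents that add atoms: prenyl bromide, BrCC=C(C)C
Why: Directed ortho-metalation occurs at C6, the site flanked by Br and OMe. This is preferred over C8 because Br adds inductive acidification at C6. Cu-catalysed SN2 alkylation installs the prenyl group, and the lithium is trapped at −78 °C to avoid benzyne formation.

**Step 5**
Reactants: 7, 8 (trimethylsilylacetylene)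
Product: 9 (7-methoxy-2,2-dimethyl-6-prenyl-5-((trimethylsilyl)ethynyl)chroman)
Conditions: PdCl2(MeCN)2 (5 mol%), XPhos (10 mol%), CuI (5 mol%), Et3N, MeCN, 90 °C
Reagents that add atoms: TMS-acetylene, C#C[Si](C)(C)C
Why: Sonogashira coupling with a bulky biaryl phosphine ligand handles the di-ortho-substituted, electron-rich aryl bromide. The prenyl alkene cannot undergo an intramolecular Heck reaction (it would need a 4-exo or 5-endo closure).

**Step 6**
Reactants: 9
Product: 10 (5-ethynyl-7-methoxy-2,2-dimethyl-6-prenylchroman)
Conditions: K2CO3, MeOH, rt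
Reagents that add atoms: none
Why: Base-mediated protodesilylation of the aryl-TMS-alkyne; the alkenes and ethers are untouched.

**Step 7**
Reactants: 11 (3,5-dimethoxyphenol), 12 (N-iodosuccinimide)
Product: 13 (2-iodo-3,5-dimethoxyphenol)
Conditions: NIS, CH2Cl2, −78 °C → 0 °C; chromatographic removal of the 4-iodo isomer
Reagents that add atoms: NIS, O=C1CCC(=O)N1I
Why: Electrophilic aromatic iodination goes ortho to the OH. This is done before any alkenes are present, so iodocyclisation cannot compete. The iodine also blocks one ortho position for the Claisen step.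

**Step 8**
Reactants: 13, 4 (prenyl bromide)
Product: 14 (2-iodo-1,5-dimethoxy-3-(prenyloxy)benzene)
Conditions: prenyl bromide, K2CO3, acetone, reflux
Reagents that add atoms: prenyl bromide, BrCC=C(C)C
Why: Williamson O-alkylation of the phenol.

**Step 9**
Reactants: 14
Product: 15 (2-iodo-3,5-dimethoxy-6-(2-methylbut-3-en-2-yl)phenol)
Conditions: BCl3, CH2Cl2, −78 → −20 °C
Reagents that add atoms: none
Why: Lewis-acid-promoted aromatic Claisen [3,3] rearrangement of the prenyl ether. It forms the quaternary 1,1-dimethylallyl carbon at the only free ortho position, since the other is blocked by iodine. No stereocentre is formed.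

**Step 10**
Reactants: 10, 15
Product: 16 (7-(2-methylbut-3-en-2-yl)-4,6-dimethoxy-2-(5-prenyl... 7'-methoxy-2,2-dimethylchroman-5'-yl)benzofuran; permethyl ether of the target)
Conditions: Pd(PPh3)2Cl2 (5 mol%), CuI (10 mol%), Et3N, DMF, 80 °C, then 100 °C to complete cyclisation
Reagents that add atoms: none
Why: Sonogashira coupling of the o-iodophenol with the terminal alkyne, followed by Cu/Pd-mediated 5-endo-dig oxy-cyclisation, gives the 2-arylbenzofuran. The phenol oxygen becomes O1, the iodinated carbon becomes C3a, and the reverse-prenyl carbon ends up at C7.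

**Step 11**
Reactants: 16
Product: 17 (Artopetelin C)
Conditions: BBr3 (6 equiv), CH2Cl2, −78 → 0 °C; cold aq. NaHCO3 quench
Reagents that add atoms: none
Why: BBr3 cleaves the three aryl methyl ethers (ArOMe → ArOH). The cold, short conditions are chosen to spare the prenyl, 1,1-dimethylallyl and chroman groups, and no stereocentres are present to scramble.

## Compound list
1 | 3-bromo-5-methoxyphenol | Oc1cc(Br)cc(OC)c1 | starting material
2 | chloromethyl methyl ether (MOMCl) | ClCOC | starting material (reagent)
3 | 1-bromo-3-methoxy-5-(methoxymethoxy)benzene | COCOc1cc(Br)cc(OC)c1 | intermediate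
4 | prenyl bromide (1-bromo-3-methylbut-2-ene) | BrCC=C(C)C | starting material (reagent)
5 | 1-bromo-5-methoxy-3-(methoxymethoxy)-2-prenylbenzene | COCOc1cc(OC)cc(Br)c1CC=C(C)C | intermediate
6 | 5-bromo-7-methoxy-2,2-dimethylchroman | COc1cc(Br)c2CCC(C)(C)Oc2c1 | intermediate
7 | 5-bromo-7-methoxy-2,2-dimethyl-6-prenylchroman | COc1cc2OC(C)(C)CCc2c(Br)c1CC=C(C)C | intermediate
8 | trimethylsilylacetylene | C#C[Si](C)(C)C | starting material (reagent)
9 | 7-methoxy-2,2-dimethyl-6-prenyl-5-(TMS-ethynyl)chroman | COc1cc2OC(C)(C)CCc2c(C#C[Si](C)(C)C)c1CC=C(C)C | intermediate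
10 | 5-ethynyl-7-methoxy-2,2-dimethyl-6-prenylchroman | COc1cc2OC(C)(C)CCc2c(C#C)c1CC=C(C)C | intermediate
11 | 3,5-dimethoxyphenol | COc1cc(O)cc(OC)c1 | starting material
12 | N-iodosuccinimide | O=C1CCC(=O)N1I | starting material (reagent)
13 | 2-iodo-3,5-dimethoxyphenol | COc1cc(OC)c(I)c(O)c1 | intermediate
14 | 2-iodo-1,5-dimethoxy-3-(prenyloxy)benzene | CC(C)=CCOc1cc(OC)cc(OC)c1I | intermediate
15 | 2-iodo-3,5-dimethoxy-6-(2-methylbut-3-en-2-yl)phenol | C=CC(C)(C)c1c(OC)cc(OC)c(I)c1O | intermediate
16 | permethyl Artopetelin C (4,6-dimethoxy-7-(1,1-dimethylallyl)-2-aryl-benzofuran) | C=CC(C)(C)c1c(OC)cc(OC)c2cc(-c3c(CC=C(C)C)c(OC)cc4c3CCC(C)(C)O4)oc12 | intermediate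
17 | Artopetelin C | C=CC(C)(C)c1c(O)cc(O)c2cc(-c3c(CC=C(C)C)c(O)cc4c3CCC(C)(C)O4)oc12 | target

## Totals
Total steps: 11. Longest linear sequence: 8 (Steps 1–6, then 10 and 11).

## Three steps most likely to fail
1. **Step 11 (global BBr3 demethylation).** The acid-labile alkenes, especially the reverse prenyl group ortho to a phenol, may cyclise or add HBr.
   - Fallback: change the protecting-group strategy. Use MOM ethers on the A-ring oxygens and the B-ring oxygen, with thermal or Eu(fod)3-promoted Claisen in Step 9, and remove them at the end with mild HCl/MeOH or MgBr2/thiol.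
2. **Step 4 (ortho-lithiation at C6 versus C8).** The wrong regioisomer would place the prenyl group between the two oxygens.
   - Fallback: build 5,7-dibromo-2,2-dimethylchroman from 3,5-dibromophenol (propargyl ether, thermal Claisen cyclisation, then reduction). Lithiate exclusively between the two bromines, prenylate, and convert the less hindered C7–Br to OMe by Cu-catalysed methoxylation.
3. **Step 9 (BCl3 Claisen).** Demethylation of the ortho OMe, or loss of the tertiary centre through cyclisation or retro-reaction, may give low yields.
   - Fallback: drop the Claisen. Brominate the ortho position of a 3,5-dimethoxyphenol derivative and form the quaternary carbon by Cu-catalysed γ-selective (SN2′) coupling of the aryl Grignard with a prenyl phosphate or chloride.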